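If you repeat spring, hold on to the charge of incoming ligand divided by the charge of starting complex, the ligand per complex, 0.500 there.

| setting | cedar | oak | ash | dawn | spring |
|---|---|---|---|---|---|
| starting complex | 0.87 M | 0.87 M | 0.87 M | 0.87 M | 0.87 M |
| incoming ligand | 0.40 M | 0.86 M | 1.3 M | 1.74 M | 0.435 M |
| remark | run made earlier | run made earlier | run made earlier |  |  |
| time |  |  |  | 10 min | 10 min |

| run | time / min | complex with three exchanged / % | complex with two exchanged / % |
|---|---|---|---|
| cedar | 0.667 | 0 | 1.1 |
| cedar | 2.00 | 1.7 | 0 |
| cedar | 3.00 | 0.2 | 0.1 |
| cedar | 5.00 | 0.2 | 2.0 |
| cedar | 8.00 | 1.3 | 1.2 |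
| oak | 0.500 | 0 | 1.9 |
| oak | 1.00 | 0 | 1.5 |
| oak | 2.00 | 0 | 3.1 |
| oak | 4.00 | 0 | 6.9 |
| oak | 8.00 | 0 | 8.1 |
| ash | 1.33 | 0 | 1.7 |
| ash | 3.00 | 0.6 | 8.4 |
| ash | 4.00 | 3.2 | 13.0 |
| ash | 6.00 | 0 | 14.2 |
| ash | 8.00 | 2.6 | 15.2 |

(readings scatter by 1 percentage point)

- what was read earlier has a scatter of 1 percentage point, one standard deviation

1. which of these holds the largest part of the starting complex at the end of dawn (starting complex / complex with one exchanged / complex with three exchanged / complex with two exchanged)
2. which of these holds the largest part of the starting complex at the end of spring (starting complex / complex with one exchanged / complex with three exchanged / complex with two exchanged)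
3. how much complex with three exchanged is there at the end of dawn, in percent of the starting complex charged

Each exchange costs one incoming ligand, which makes incoming ligand the limiting reagent in spring. So the balance holds starting complex at 50.0% of its charge or above. Turn the question round: for starting complex to lose first place in spring, the ligand per complex would have to stand above 0.5. Spring stands exactly on that line, and any ligand left unused or spent on a second exchange keeps starting complex further ahead.

In dawn the ligand per complex is 2.00, so the subtraction gives nothing to hold and the readings must serve. For the opposite outcome there, two exchanged would have to overtake one exchanged, or starting complex would have to stay ahead of one exchanged, and the earlier runs read neither of that pair. On the first route, ash, at 1.49, reads two exchanged at 15.2% after 8.00 min, and oak, at 0.989, reads 8.1%. So I put one exchanged first in dawn, as a judgement, with the second route still open. Three exchanged in ash reads between 0% and 3.2%, with a scatter of 1 percentage point, so I expect a small figure for dawn.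

The forecast agrees on the order, giving complex with one exchanged for dawn, starting complex for spring and 6% of three exchanged in dawn, on the ground that “the first exchange takes most of the ligand within minutes”.

    starting complex + incoming ligand ⇌ leaving ligand + complex with one exchanged (K = 2.60, k = 0.270 L mol⁻¹ min⁻¹)
    complex with one exchanged + incoming ligand ⇌ leaving ligand + complex with two exchanged (K = 0.440, k = 0.150 L mol⁻¹ min⁻¹)
    complex with two exchanged + incoming ligand ⇌ leaving ligand + complex with three exchanged (K = 0.160, k = 0.110 L mol⁻¹ min⁻¹)
    leaving ligand → by-product carried off (k = 0.0360 min⁻¹)

Dawn ends with complex with one exchanged at 52.1% and three exchanged at 3.79%. Spring, at 0.500 ligand per complex, ends with starting complex at 64.4%, and after 100 min it still holds 56.1%, above the 50.0% of the balance. Three exchanged in dawn stays that low partly because leaving ligand turns it back and partly because you read at 10.0 min and not at 100 min. With that way back removed, dawn reads 12.6% at the asked time, and left to the later time it reads 14.6%.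

The readings are simulated with made-up constants, noise included.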